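Numbering used throughout: bicyclic compounds carry drimane numbers (ring A = C1–C5 and C10; ring B = C5–C10; C11 on C9, C12 on C8, two methyls on C4, angular methyl on C10; "11-nor" = C11 absent); monocyclic intermediates are numbered as cyclohex-2-en-1-ones.

## Analysis of the target

The target is a drimane sesquiterpene: a trans-fused decalin whose C11 methylene on C9 is joined through an ether oxygen to C7 of a coumarin. It has five stereocenters, (2S,3S,5S,9R,10R). C5 and the quaternary C10 define the trans ring fusion, the C11 arm on C9 is equatorial and cis to the C10 methyl group, and the C2 and C3 hydroxyls form a trans-diequatorial diol with O3 cis and O2 trans to that methyl group. This decalin appears to be antipodal to that of the common drimanes such as drimenol, so the chiral-pool source is chosen from the C5 configuration and not from habit. Sensitive sites are the coumarin lactone and its enoate double bond (hydrides, boranes, ylides, strong base), the trisubstituted C7=C8 alkene (acid, electrophiles, migration to the tetrasubstituted position), and the allylic C9–H, which would be labile if C11 were ever a carbonyl carbon. The difficulty lies in the contiguous array C4 (quaternary), C5 and C10 (quaternary), in placing two secondary hydroxyls with a trans relation next to the gem-dimethyl carbon, and in setting C9 beside the C7=C8 bond without enolate chemistry. Two features carry the plan. Ring B, with its C8 methyl, C7=C8 alkene, C9 carbon and C5 stereocenter, is the skeleton of carvone. In ring A the C1–C2 bond lies next to the oxygenated C3, so a C1=C2 alkene made by metathesis can be hydrated at C2 anti to O3.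

## Retrosynthetic reasoning

**C11–O(aryl) bond.** The target 24 is traced to its acetonide 23 and this to the primary alcohol 21 and umbelliferone 22. The coumarin tolerates neither boranes nor ylides, so it is attached last, by a redox condensation at a primary carbon where no stereocenter is at stake.

**C9–H and C11–O bonds.** Alcohol 21 is traced to the exocyclic diene 19 and this to the C9 ketone 18. Hydroboration of a C9=C11 methylene group puts oxygen on C11 and hydrogen on C9 in one operation. The hydrogen should enter anti to the axial C10 methyl group, so C9 is set by the substrate and C11 never passes through an epimerizable carbonyl stage. The C9 carbonyl is the carvone carbonyl and has no other duty.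

**C2–O bond.** Acetonide 18 comes from diol 17, and 17 from the allylic alcohol 15 by hydroboration of C1=C2. Boron should go to C2, the alkene carbon next to the carbinol carbon and remote from quaternary C10, on the face opposite O3 and the axial methyls. A single double hydroboration of a triene was weighed and set aside. Once C9 is methylenated and hydroborated, C7=C8 is an ordinary trisubstituted alkene with an open C7, and it would be no less reactive than the doubly flanked C1=C2 bond. The ring A hydroboration is therefore placed at the stage of 15, where C7=C8 is still the electron-poor alkene of an enone. The C9=C11 hydroboration follows later with a hindered dialkylborane that leaves C7=C8 alone.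

**C3 carbonyl.** Alcohol 15 comes from dienedione 14 by 1,2-reduction. The forward step must tell the two enone carbonyls apart (C3 is open on its C2 side, C9 is flanked on both sides) and deliver hydride anti to the axial methyls.

**C1=C2 bond (key disconnection).** Dienedione 14 is opened at C1=C2 to the monocyclic dienone 13. This is the only ring A bond whose formation creates no stereocenter, and it leaves exactly the alkene the diol needs. What is gained is that ring A is reduced to two vinyl groups on a ring B that already holds C5 and C10.

**C2–C3 bond and C3 oxidation level.** Vinyl ketone 13 comes from allylic alcohol 12, and 12 from the neopentylic aldehyde 11 by addition of a vinyl organometallic. The aldehyde has to react in the presence of the hindered C9 ketone.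

**C4 quaternary carbon.** Aldehyde 11 comes from its lower homologue 10 by methylation with iodomethane 2. Aldehyde 10 comes from epoxide 9 by a 1,2-hydride shift, and 9 from the isopropenyl group of 8. In this way the isopropenyl group of carvone supplies C4, one C4 methyl and C3.

**C10 quaternary carbon.** Vinyl compound 8 comes from aldol adduct 7 by dehydration. Adduct 7 comes from methyl ketone 4 and acetaldehyde 5, and 4 from (S)-carvone 1 and iodomethane 2. The second electrophile enters anti to the C5 substituent, which puts the two-carbon arm (C1, C2) trans and the methyl cis to the C5 side chain, as the trans ring fusion requires. The S configuration of 1 is the C5 configuration of the target.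

## Alternatives that were turned down

**Alternative 1:** Ring B is cut at C9–C10 and C7–C8, leading to the ring A diene ester A1, in which the C2 oxygen carries a but-2-ynoyl group.
- **Forward key step:** heating A1 gives an intramolecular Diels–Alder reaction (diene C10=C5–C6=C7, dienophile C8≡C9) to the tricyclic lactone A2, whose lactone ties C11 to O2.
- **For:** ring B, the C10 quaternary center (relayed from C2 through the tether), C11 and C12 arrive in one step, and O2 and O3 are in place and differentiated beforehand. On this point it is stronger than the chosen route, which needs late borane chemistry for O2 and C11.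
- **Against:** A2 is a 1,4-diene with C5=C6 and C8=C9. Neither C5 nor C9 is yet a stereocenter. C5=C6 must be reduced with the correct face for a trans fusion, and C8=C9 must be moved out of conjugation into C7=C8 with H9 on the right face, against the thermodynamic preference. The diene terminus C10 is fully substituted and the dienophile carries a β-methyl group, so forcing temperatures are expected. A1 itself needs an enantioselective synthesis.
- **Comparison:** the chosen route has C5 fixed from the first step and never moves C7=C8; it pays with two separate hydroborations.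

**Alternative 2:** Only C9–C10 is cut, leading to the monocyclic enoate A3.
- **Forward key step:** a strong acid (chlorosulfonic acid, or SnCl4 with a proton source) protonates C5 of the C5=C10 alkene, the C10 cation is taken by C9 of the enoate, and loss of H7 gives the decalin ester A4.
- **For:** ring B and the C5, C9 and C10 stereocenters are formed in one step through a chair-like closure, and C11 arrives as an ester. In step economy to the decalin this is clearly better than the chosen route.
- **Against:** A4 has no oxygen at C2, so the trans-diol must be completed afterwards by oxidation at C3, α-oxygenation and reduction, which spends the saved steps on enolate chemistry. The absolute configuration rests on the single C3 acetoxy center of A3, which must be made enantiopure and must relay to the face of protonation at C5. Proton loss from the C8 cation can go to C7, C9 or C12, with the conjugated isomer as the sink. The electron-poor enoate needs very strong acid.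
- **Comparison:** the chosen route takes C5 and the C7=C8/C12 array from carvone, leaves nothing to the fate of a cation, and makes the diol from the alkene its key step creates.

**Alternative 3:** C7–C8 and C8–C9 are cut, removing C8 with its methyl group and leading to the trans-hydrindanone silyl enol ether A5.
- **Forward key step:** chloro(methyl)carbene from 1,1-dichloroethane and n-BuLi adds to the C7=C9 enol ether of A5, and the chlorosiloxycyclopropane opens with loss of chloride and silyl to the ring-enlarged α-methyl enone A6.
- **For:** A6 is identical with compound 18 of the chosen route, so the endgame is shared. The diol is installed before ring B holds any alkene, so the site-selectivity problem of the ring A hydroboration does not arise. On this point it is stronger.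
- **Against:** the key step adds one carbon and no stereocenter. The trans-hydrindane fusion at C5, the adjacent C4 and C10 quaternary carbons and the trans-diol must all be built on A5 first, a long prelude. The carbenoid is thermally fragile and must reach an enol ether next to quaternary C10.
- **Comparison:** the chosen route reaches the same 18 from a starting material that already contains the six-membered ring B with its methyl enone.

Key step: step 9

Assumption: the C6 epimers of 4 and the epimers at the carbinol, oxirane and formyl-bearing carbons of 7, 9, 10 and 12 are carried as mixtures, because each of these centers is later flattened or becomes the gem-dimethyl carbon.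

## Route

Step 1
Reactants: 1 (S)-carvone; 2 iodomethane
Product: 4 (5S)-2,6-dimethyl-5-(prop-1-en-2-yl)cyclohex-2-en-1-one (both C6 epimers), via lithium enolate 3 (not isolated)
Conditions: LDA, THF, −78 °C; MeI, −78 → 0 °C
Reagents that add atoms: iodomethane (2), CI
Why: Kinetic α′-deprotonation of the enone gives the cross-conjugated lithium enolate, which is C-methylated (enolate alkylation); the configuration at C6 is irrelevant because this carbon is enolized again in step 2.

Step 2
Reactants: 4 the methyl ketone from step 1; 5 acetaldehyde
Product: 7 (5R,6S)-6-(1-hydroxyethyl)-2,6-dimethyl-5-(prop-1-en-2-yl)cyclohex-2-en-1-one (both carbinol epimers), via lithium enolate 6 (not isolated)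
Conditions: LDA, THF, −78 °C; CH3CHO, −78 °C; AcOH quench at −78 °C
Reagents that add atoms: acetaldehyde (5), CC=O
Why: Aldol addition of the tetrasubstituted enolate; the aldehyde should approach anti to the neighbouring isopropenyl group, which sits pseudoaxial to avoid allylic strain, so the new quaternary carbon carries the two-carbon arm trans and the methyl cis to the C5 substituent. The cold acidic quench forestalls retro-aldol cleavage.

Step 3
Reactants: 7 the aldol adduct
Product: 8 (5R,6R)-6-ethenyl-2,6-dimethyl-5-(prop-1-en-2-yl)cyclohex-2-en-1-one
Conditions: Martin sulfurane Ph2S[OC(CF3)2Ph]2, CH2Cl2, 0 °C → rt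
Reagents that add atoms: none
Why: Sulfurane dehydration of a secondary alcohol; the only β-hydrogens are those of the methyl group (the other neighbour is quaternary), so only the terminal vinyl group can form, and the near-neutral medium does not provoke retro-aldol cleavage.

Step 4
Reactants: 8 the vinyl ketone-free triene
Product: 9 (5S,6R)-6-ethenyl-2,6-dimethyl-5-(2-methyloxiran-2-yl)cyclohex-2-en-1-one (both oxirane epimers)
Conditions: mCPBA, NaHCO3, CH2Cl2, 0 °C
Reagents that add atoms: mCPBA (3-chloroperbenzoic acid), OOC(=O)c1cccc(Cl)c1
Why: Prilezhaev epoxidation; the 1,1-disubstituted isopropenyl alkene is the most electron-rich, while the monosubstituted vinyl group and the enone alkene should react far more slowly.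

Step 5
Reactants: 9 the epoxide
Product: 10 2-[(1R,2R)-2-ethenyl-2,4-dimethyl-3-oxocyclohex-4-en-1-yl]propanal (both C2 epimers)
Conditions: BF3·OEt2 (cat.), CH2Cl2, −78 → −30 °C
Reagents that add atoms: none
Why: Meinwald rearrangement; the Lewis acid opens the oxirane at its tertiary carbon and a 1,2-hydride shift from the CH2O carbon gives the aldehyde; the new α-center is flattened in step 6.

Step 6
Reactants: 10 the aldehyde; 2 iodomethane
Product: 11 2-[(1R,2R)-2-ethenyl-2,4-dimethyl-3-oxocyclohex-4-en-1-yl]-2-methylpropanal
Conditions: MeI (excess), then KOtBu (1.05 equiv), THF, −20 → 0 °C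
Reagents that add atoms: iodomethane (2), CI
Why: C-Methylation of an α-branched aldehyde enolate builds the C4 quaternary carbon; the aldehyde α-hydrogen is far more acidic than the γ-hydrogens of the enone, one equivalent of base is used and the enolate is trapped as it forms. C5 is not acidic and is not touched.

Step 7
Reactants: 11 the neopentylic aldehyde
Product: 12 (5R,6R)-6-ethenyl-5-(3-hydroxy-2-methylpent-4-en-2-yl)-2,6-dimethylcyclohex-2-en-1-one (both carbinol epimers)
Conditions: CH2=CHMgBr (1.1 equiv), THF, −78 °C; aq. NH4Cl
Reagents that add atoms: vinylmagnesium bromide, C=C[Mg]Br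
Why: Grignard 1,2-addition; at −78 °C the aldehyde should be far more electrophilic than the conjugated C9 ketone, which is flanked by a quaternary and a methyl-bearing carbon. The carbinol center is oxidized in step 8.

Step 8
Reactants: 12 the allylic alcohol
Product: 13 (5R,6R)-6-ethenyl-2,6-dimethyl-5-(2-methyl-3-oxopent-4-en-2-yl)cyclohex-2-en-1-one
Conditions: Dess–Martin periodinane, NaHCO3, CH2Cl2, 0 °C → rt
Reagents that add atoms: none
Why: Periodinane oxidation of a secondary allylic alcohol to the vinyl ketone under buffered, non-nucleophilic conditions that should spare the conjugate acceptor; the product is used without delay.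

Step 9
Reactants: 13 the dienone with C10 vinyl and C4 acryloyl groups
Product: 14 (5R,10R)-11-nordrima-1,7-diene-3,9-dione
Conditions: second-generation Grubbs catalyst RuCl2(=CHPh)(H2IMes)(PCy3) (5–10 mol %), CH2Cl2 (5 mM), 40 °C
Reagents that add atoms: none
Why: The benzylidene complex should load onto the C10 vinyl group, the more electron-rich of the two terminal alkenes, by [2+2] cycloaddition and cycloreversion, giving a ruthenium alkylidene at C1. This carbene adds intramolecularly across the terminal C=C bond of the acryloyl unit, and the ruthenacyclobutane opens to the C1=C2 bond and Ru=CH2, which carries the chain and leaves as ethylene, making the closure irreversible. The closest known reaction type is ring-closing metathesis of a vinyl ketone with a terminal alkene to a cyclohex-2-en-1-one. Ring A closes as a six-membered ring through the C1=C2 double bond between the ends of a 1,7-diene, and in a ring of this size the alkene can only be cis. No stereocenter is formed, and C5 and C10 cannot epimerize because C10 is quaternary and C5 is not alpha to a carbonyl group. The step needs site selectivity among four alkenes and ring closure in preference to cross-metathesis. The C7=C8 bond is trisubstituted, electron-poor and could only lead to a bridged ring, so it should be ignored, and high dilution suppresses dimerization. The trans relation of the two side chains, both equatorial on the ring B half-chair, and the gem-dimethyl group at C4 hold the vinyl and acryloyl groups gauche and close together.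

Step 10
Reactants: 14 the dienedione
Product: 15 (3R,5R,10R)-3-hydroxy-11-nordrima-1,7-dien-9-one
Conditions: NaBH4 (1.0 equiv), CeCl3·7H2O, MeOH, −78 °C
Reagents that add atoms: none
Why: Luche 1,2-reduction; the C3 carbonyl has an unsubstituted sp2 CH on one side, whereas C9 lies between quaternary C10 and methyl-bearing C8, so C3 should react first. Hydride should attack axially, anti to the axial methyls on C4 and C10, giving the equatorial 3-hydroxyl cis to the C10 methyl group.

Step 11
Reactants: 15 the allylic alcohol
Product: 17 (2S,3S,5R,10R)-2,3-dihydroxy-11-nordrim-7-en-9-one, via organoborane 16 (not isolated)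
Conditions: BH3·THF (1.5 equiv), THF, −20 → 0 °C; MeOH; Me3NO, THF, 65 °C; aq. work-up
Reagents that add atoms: trimethylamine N-oxide, C[N+](C)(C)[O-]
Why: Hydroboration–oxidation of a cyclic allylic alcohol; boron should go to C2 (next to the carbinol carbon and remote from quaternary C10) on the face anti to O3 and to the axial C4 and C10 methyls, and oxidation with retention gives the trans-diequatorial diol. It is run at this stage because C7=C8 is still deactivated by conjugation and borane should add to an isolated cis-alkene faster than it reduces a doubly flanked conjugated ketone. The amine oxide is a non-basic oxidant that leaves the enone alone.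

Step 12
Reactants: 17 the diol
Product: 18 (2S,3S,5R,10R)-2,3-(isopropylidenedioxy)-11-nordrim-7-en-9-one
Conditions: Me2C(OMe)2, CSA (cat.), CH2Cl2, rt
Reagents that add atoms: 2,2-dimethoxypropane, COC(C)(C)OC
Why: Acetal exchange gives the trans-fused dioxolane of the diequatorial diol, which masks both hydroxyls against ylide, borane and the redox condensation without silyl migration.

Step 13
Reactants: 18 the acetonide ketone
Product: 19 (2S,3S,5S,10R)-2,3-(isopropylidenedioxy)-9-methylidene-11-nordrim-7-ene
Conditions: Ph3PCH3Br, KOtBu, toluene, 90 °C
Reagents that add atoms: methyltriphenylphosphonium bromide, C[P+](c1ccccc1)(c1ccccc1)c1ccccc1.[Br-]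
Why: Wittig methylenation under the hot conditions used for hindered ketones; the C9 carbonyl has no α-hydrogen on the C10 side, so the main demand is forcing the ylide onto a flanked carbonyl carbon.

Step 14
Reactants: 19 the exocyclic diene
Product: 21 (2S,3S,5S,9R,10R)-2,3-(isopropylidenedioxy)drim-7-en-11-ol, via C11 trialkylborane 20 (not isolated)
Conditions: 9-BBN, THF, 0 °C → rt; NaOH, H2O2, 0 °C
Reagents that add atoms: hydrogen peroxide, OO
Why: Hydroboration–oxidation with a hindered dialkylborane, which should add only to the terminal 1,1-disubstituted alkene (boron on C11) and leave the trisubstituted C7=C8 bond. Hydrogen should reach C9 from the face opposite the axial C10 methyl group, so H9 becomes axial and C11 equatorial (9R).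

Step 15
Reactants: 21 the primary alcohol; 22 umbelliferone
Product: 23 7-{[(2S,3S,5S,9R,10R)-2,3-(isopropylidenedioxy)drim-7-en-11-yl]oxy}-2H-chromen-2-one
Conditions: PPh3, DIAD, THF, 0 °C → rt
Reagents that add atoms: umbelliferone (22), Oc1ccc2ccc(=O)oc2c1
Why: Mitsunobu etherification of a primary alcohol with an acidic phenol; C11 is not a stereocenter, and the neutral conditions leave the lactone, the acetonide and the alkene untouched.

Step 16
Reactants: 23 the acetonide ether
Product: 24 7-{[(2S,3S,5S,9R,10R)-2,3-dihydroxydrim-7-en-11-yl]oxy}-2H-chromen-2-one (target)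
Conditions: AcOH–H2O (4:1), 40 °C
Reagents that add atoms: none
Why: Acid hydrolysis of a strained trans-fused acetonide, which should proceed under conditions too mild to isomerize the C7=C8 alkene or open the coumarin.

## Compound list

1 | (S)-carvone, (5S)-2-methyl-5-(prop-1-en-2-yl)cyclohex-2-en-1-one | CC1=CC[C@H](C(C)=C)CC1=O | starting material
2 | iodomethane | CI | starting material
3 | lithium enolate of 1 (C1=C6 enolate) | CC1=CC[C@H](C(C)=C)C=C1[O-].[Li+] | intermediate (not isolated)
4 | (5S)-2,6-dimethyl-5-(prop-1-en-2-yl)cyclohex-2-en-1-one (C6 epimers) | CC1=CC[C@H](C(C)=C)C(C)C1=O | intermediate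
5 | acetaldehyde | CC=O | starting material
6 | lithium enolate of 4 (C1=C6 enolate) | CC1=CC[C@H](C(C)=C)C(C)=C1[O-].[Li+] | intermediate (not isolated)
7 | (5R,6S)-6-(1-hydroxyethyl)-2,6-dimethyl-5-(prop-1-en-2-yl)cyclohex-2-en-1-one (carbinol epimers) | CC1=CC[C@H](C(C)=C)[C@@](C)(C(C)O)C1=O | intermediate
8 | (5R,6R)-6-ethenyl-2,6-dimethyl-5-(prop-1-en-2-yl)cyclohex-2-en-1-one | CC1=CC[C@H](C(C)=C)[C@@](C)(C=C)C1=O | intermediate
9 | (5S,6R)-6-ethenyl-2,6-dimethyl-5-(2-methyloxiran-2-yl)cyclohex-2-en-1-one (oxirane epimers) | CC1=CC[C@H](C2(C)CO2)[C@@](C)(C=C)C1=O | intermediate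
10 | 2-[(1R,2R)-2-ethenyl-2,4-dimethyl-3-oxocyclohex-4-en-1-yl]propanal (C2 epimers) | CC1=CC[C@H](C(C)C=O)[C@@](C)(C=C)C1=O | intermediate
11 | 2-[(1R,2R)-2-ethenyl-2,4-dimethyl-3-oxocyclohex-4-en-1-yl]-2-methylpropanal | CC1=CC[C@H](C(C)(C)C=O)[C@@](C)(C=C)C1=O | intermediate
12 | (5R,6R)-6-ethenyl-5-(3-hydroxy-2-methylpent-4-en-2-yl)-2,6-dimethylcyclohex-2-en-1-one (carbinol epimers) | CC1=CC[C@H](C(C)(C)C(O)C=C)[C@@](C)(C=C)C1=O | intermediate
13 | (5R,6R)-6-ethenyl-2,6-dimethyl-5-(2-methyl-3-oxopent-4-en-2-yl)cyclohex-2-en-1-one | CC1=CC[C@H](C(C)(C)C(=O)C=C)[C@@](C)(C=C)C1=O | intermediate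
14 | (5R,10R)-11-nordrima-1,7-diene-3,9-dione, (4aR,8aR)-2,5,5,8a-tetramethyl-4a,8a-dihydronaphthalene-1,6(4H,5H)-dione | CC1=CC[C@@H]2C(C)(C)C(=O)C=C[C@@]2(C)C1=O | intermediate
15 | (3R,5R,10R)-3-hydroxy-11-nordrima-1,7-dien-9-one | CC1=CC[C@@H]2C(C)(C)[C@H](O)C=C[C@@]2(C)C1=O | intermediate
16 | 2-boryl-3-boryloxy-11-nordrim-7-en-9-one (organoborane) | CC1=CC[C@@H]2C(C)(C)[C@H](OB)[C@@H](B)C[C@@]2(C)C1=O | intermediate (not isolated)
17 | (2S,3S,5R,10R)-2,3-dihydroxy-11-nordrim-7-en-9-one | CC1=CC[C@@H]2C(C)(C)[C@H](O)[C@@H](O)C[C@@]2(C)C1=O | intermediate
18 | (2S,3S,5R,10R)-2,3-(isopropylidenedioxy)-11-nordrim-7-en-9-one | CC1=CC[C@@H]2C(C)(C)[C@@H]3OC(C)(C)O[C@H]3C[C@@]2(C)C1=O | intermediate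
19 | (2S,3S,5S,10R)-2,3-(isopropylidenedioxy)-9-methylidene-11-nordrim-7-ene | CC1=CC[C@@H]2C(C)(C)[C@@H]3OC(C)(C)O[C@H]3C[C@@]2(C)C1=C | intermediate
20 | 11-(9-borabicyclo[3.3.1]nonan-9-yl)-2,3-(isopropylidenedioxy)drim-7-ene | CC1=CC[C@@H]2C(C)(C)[C@@H]3OC(C)(C)O[C@H]3C[C@@]2(C)[C@@H]1CB1C2CCCC1CCC2 | intermediate (not isolated)
21 | (2S,3S,5S,9R,10R)-2,3-(isopropylidenedioxy)drim-7-en-11-ol | CC1=CC[C@@H]2C(C)(C)[C@@H]3OC(C)(C)O[C@H]3C[C@@]2(C)[C@@H]1CO | intermediate
22 | umbelliferone, 7-hydroxy-2H-chromen-2-one | Oc1ccc2ccc(=O)oc2c1 | starting material
23 | 7-{[(2S,3S,5S,9R,10R)-2,3-(isopropylidenedioxy)drim-7-en-11-yl]oxy}-2H-chromen-2-one | CC1=CC[C@@H]2C(C)(C)[C@@H]3OC(C)(C)O[C@H]3C[C@@]2(C)[C@@H]1COc1ccc2ccc(=O)oc2c1 | intermediate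
24 | 7-{[(2S,3S,5S,9R,10R)-2,3-dihydroxydrim-7-en-11-yl]oxy}-2H-chromen-2-one | CC1=CC[C@@H]2C(C)(C)[C@H](O)[C@@H](O)C[C@@]2(C)[C@@H]1COc1ccc2ccc(=O)oc2c1 | target

## Step count and least certain steps

Total step count: 16. Longest linear sequence: 16 steps, from 1 to 24; 22 enters at step 15.

**Step 9 (key step).** Initiation at the neopentylic C10 vinyl group may be slow and the acryloyl partner is electron-poor, so catalyst decay and intermolecular metathesis may outrun ring closure. Fallback, from 11 back to 14: methylmagnesium bromide at −78 °C should give the methyl carbinol F1, and Dess–Martin oxidation the methyl ketone F2. Cleavage of the C10 vinyl group with OsO4 (cat.) and NaIO4, which should spare the electron-poor C7=C8 bond, gives the keto aldehyde F3. Intramolecular aldol condensation of the methyl ketone with the non-enolizable C10 formyl group (piperidine, AcOH, benzene, 80 °C) then closes ring A and forms C1=C2, arriving at 14.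

**Step 11.** Borane may reduce the C9 carbonyl and then add across C7=C8, or boron may be placed at C1 instead of C2. Over-reduction at C9 alone would be corrected by manganese dioxide, which reoxidizes only the allylic carbinol. Fallback, from 14 back to 17: hydrogenation with RhCl(PPh3)3 should saturate only the disubstituted C1=C2 bond, giving the diketone F4. LDA and Me3SiCl then give the C2=C3 silyl enol ether F5, since only the C3 ketone has α-hydrogens. Rubottom oxidation with mCPBA from the face opposite the axial methyls gives the 2-hydroxy-3-ketone F6, and hydroxyl-directed reduction with Me4NBH(OAc)3 delivers hydride syn to O2 to give the trans-diol 17.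

**Step 13.** The ylide may fail to add to the flanked C9 carbonyl, or it may act as a base at the γ-positions and stall the reaction as a dienolate. Fallback, from 18 back to 19: Me3SiCH2Li with CeCl3 (a small, weakly basic nucleophile) should add to the carbonyl to give the β-hydroxysilane F7, and KH in THF effects the Peterson elimination to 19.

**Step 14.** Facial selectivity at C9 may be poor, with hydrogen delivered from the side of the C10 methyl group, or the conjugated diene may react sluggishly. Fallback, from 18 back to 21 (bypassing 19 and 20): dimethylsulfonium methylide (Corey–Chaykovsky) should add axially, anti to the C10 methyl group, to give the spiro vinyl epoxide F8. With Pd2(dba)3, PBu3, HCO2H and Et3N, zerovalent palladium ionizes the allylic C9–O bond with inversion, and the hydride from formate is transferred from palladium to C9. H9 thus arrives on the face opposite the former C–O bond, C7=C8 stays in place, and 21 results.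

**Step 6.** Deprotonation at the γ-positions of the enone may compete with aldehyde enolization, leading to methylation at the ring α-carbon, and the hindered aldehyde enolate may be O-methylated or undergo aldol condensation. Fallback, from 10 back to 11: soft enolization with Me3SiCl and Et3N in DMF gives the silyl enol ether F9. Simmons–Smith cyclopropanation with Et2Zn and CH2I2, fastest at the electron-rich enol ether, gives the siloxycyclopropane F10. Ring opening with K2CO3 in MeOH toward the CH2 carbon turns that carbon into the second methyl group of 11.

**Step 10.** Hydride may also attack the C9 carbonyl, or attack C3 from the wrong face. Fallback, from 14 back to 15: iBu2AlH at −78 °C reduces both carbonyls to the diol F11. TBSCl and imidazole should silylate the more accessible 3-hydroxyl to give F12, Dess–Martin oxidation of the remaining C9 carbinol gives the silyl ether enone F13, and Bu4NF releases 15.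

## Further compounds

F1 | step 9 | (5R,6R)-6-ethenyl-5-(3-hydroxy-3-methylbutan-2-yl... corrected: 3-hydroxy-2-methylbutan-2-yl)-2,6-dimethylcyclohex-2-en-1-one (carbinol epimers) | CC1=CC[C@H](C(C)(C)C(C)O)[C@@](C)(C=C)C1=O
F2 | step 9 | (5R,6R)-6-ethenyl-2,6-dimethyl-5-(2-methyl-3-oxobutan-2-yl)cyclohex-2-en-1-one | CC1=CC[C@H](C(C)(C)C(C)=O)[C@@](C)(C=C)C1=O
F3 | step 9 | (1S,6R)-1,3-dimethyl-6-(2-methyl-3-oxobutan-2-yl)-2-oxocyclohex-3-ene-1-carbaldehyde | CC1=CC[C@H](C(C)(C)C(C)=O)[C@@](C)(C=O)C1=O
F4 | step 11 | (5R,10R)-11-nordrim-7-ene-3,9-dione | CC1=CC[C@@H]2C(C)(C)C(=O)CC[C@@]2(C)C1=O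
F5 | step 11 | (5R,10R)-3-(trimethylsilyloxy)-11-nordrima-2,7-dien-9-one | CC1=CC[C@@H]2C(C)(C)C(O[Si](C)(C)C)=CC[C@@]2(C)C1=O
F6 | step 11 | (2S,5R,10R)-2-hydroxy-11-nordrim-7-ene-3,9-dione | CC1=CC[C@@H]2C(C)(C)C(=O)[C@@H](O)C[C@@]2(C)C1=O
F7 | step 13 | (2S,3S,5R,10R)-2,3-(isopropylidenedioxy)-9-[(trimethylsilyl)methyl]-11-nordrim-7-en-9-ol (C9 epimers) | CC1=CC[C@@H]2C(C)(C)[C@@H]3OC(C)(C)O[C@H]3C[C@@]2(C)C1(O)C[Si](C)(C)C
F8 | step 14 | (2S,3S,5R,9R,10R)-9,11-epoxy-2,3-(isopropylidenedioxy)drim-7-ene | CC1=CC[C@@H]2C(C)(C)[C@@H]3OC(C)(C)O[C@H]3C[C@@]2(C)[C@@]14CO4
F9 | step 6 | (5R,6R)-6-ethenyl-2,6-dimethyl-5-[1-(trimethylsilyloxy)prop-1-en-2-yl]cyclohex-2-en-1-one (E and Z) | CC1=CC[C@H](C(C)=CO[Si](C)(C)C)[C@@](C)(C=C)C1=O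
F10 | step 6 | (5R,6R)-6-ethenyl-2,6-dimethyl-5-[1-methyl-2-(trimethylsilyloxy)cyclopropyl]cyclohex-2-en-1-one (cyclopropane isomers) | CC1=CC[C@H](C2(C)CC2O[Si](C)(C)C)[C@@](C)(C=C)C1=O
F11 | step 10 | (3R,5R,10R)-11-nordrima-1,7-diene-3,9-diol (C9 epimers) | CC1=CC[C@@H]2C(C)(C)[C@H](O)C=C[C@@]2(C)C1O
F12 | step 10 | (3R,5R,10R)-3-(tert-butyldimethylsilyloxy)-11-nordrima-1,7-dien-9-ol (C9 epimers) | CC1=CC[C@@H]2C(C)(C)[C@H](O[Si](C)(C)C(C)(C)C)C=C[C@@]2(C)C1O
F13 | step 10 | (3R,5R,10R)-3-(tert-butyldimethylsilyloxy)-11-nordrima-1,7-dien-9-one | CC1=CC[C@@H]2C(C)(C)[C@H](O[Si](C)(C)C(C)(C)C)C=C[C@@]2(C)C1=O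
A1 | alternative 1 | trans-6-(tert-butyldimethylsilyloxy)-4-ethenyl-3,5,5-trimethylcyclohex-3-en-1-yl but-2-ynoate | CC#CC(=O)O[C@H]1CC(C)=C(C=C)C(C)(C)[C@@H]1O[Si](C)(C)C(C)(C)C
A2 | alternative 1 | 11,2-lactone of 3-(tert-butyldimethylsilyloxy)-2-hydroxydrima-5,8-dien-11-oic acid | CC1=C2C(=O)O[C@H]3C[C@]2(C)C(=CC1)C(C)(C)[C@@H]3O[Si](C)(C)C(C)(C)C
A3 | alternative 2 | methyl (2E)-5-(5-acetoxy-2,6,6-trimethylcyclohex-1-en-1-yl)-3-methylpent-2-enoate | COC(=O)/C=C(\C)CCC1=C(C)CC[C@@H](OC(C)=O)C1(C)C
A4 | alternative 2 | methyl 3-acetoxydrim-7-en-11-oate of the target series | CC1=CC[C@@H]2C(C)(C)[C@H](OC(C)=O)CC[C@@]2(C)[C@@H]1C(=O)OC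
A5 | alternative 3 | C7=C9 trimethylsilyl enol ether of the trans-hydrindan-9-one with ring A acetonide, C4 gem-dimethyl and C10 methyl groups (C8 absent) | C[Si](C)(C)OC1=CC[C@@H]2C(C)(C)[C@@H]3OC(C)(C)O[C@H]3C[C@@]12C
A6 | alternative 3 | (2S,3S,5R,10R)-2,3-(isopropylidenedioxy)-11-nordrim-7-en-9-one (identical with 18) | CC1=CC[C@@H]2C(C)(C)[C@@H]3OC(C)(C)O[C@H]3C[C@@]2(C)C1=O
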